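Late in a run the left-handed substrate must have thinned more than the right-handed one, since its coupling step has the larger constant, so I asked how late 12 h is in these flasks.

| setting | maple | birch | larch |
|---|---|---|---|
| left-handed substrate | 0.50 M | 0.50 M | 0.50 M |
| solid reagent | 0.750 M | 0.750 M | 0.750 M |
| precatalyst | 2.3 mM | 2.3 mM | 2.3 mM |
| right-handed substrate | 0.50 M | 0.50 M | 0.50 M |
| temperature | 50 °C | 80 °C | 65 °C |
| time | 12 h | 12 h | 12 h |

    precatalyst → catalyst (k1 = 4.8 × 10⁻⁵ /s, Ea1 = 110 kJ/mol)
    solid reagent ⇌ coupling partner, rate k2*(cs2 - [coupling partner]) while solid is left; crystals form when [coupling partner] > cs2 (cs2 = 49 mM, k2 = 2.9 × 10⁻⁵ /s)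
    coupling partner → decomposed reagent (k3 = 1.7 × 10⁻⁶ /s, Ea3 = 122 kJ/mol)
    coupling partner + catalyst + right-handed substrate → catalyst + right-handed product (k4 = 8.4 × 10⁻⁴ /M²/s, Ea4 = 46.0 kJ/mol)
    coupling partner + catalyst + left-handed substrate → catalyst + left-handed product (k5 = 0.0056 /M²/s, Ea5 = 43.0 kJ/mol)
    (constants at 50 °C)

- catalyst is single-handed; left-handed substrate and right-handed substrate are mirror images of each other, charged as a racemate, each of them at the stated concentration
- as a solid, counted per litre of solution: solid reagent
- the constants hold at 50 °C; other temperatures follow from the activation energies
- at the start none of the solid reagent is in solution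

1. the flask that comes out highest in share of left-handed product in all that became left-handed product or right-handed product, or "all alike" when all lie within 1.5 percentage points (maple / birch / larch / all alike)
2. share of left-handed product in all that became left-handed product or right-handed product, maple
3. share of left-handed product in all that became left-handed product or right-handed product, birch
4. share of left-handed product in all that became left-handed product or right-handed product, larch

One thing looked contradictory. From maple to birch, the coldest flask to the hottest, the decomposition of coupling partner speeds up by a factor 47, while the coupling steps speed up by only 3.9 and 4.3, and yet I expected the share to barely move. Both coupling steps carry the same coupling partner and the same catalyst, so these cancel in the ratio of the two rates. What remains is the selectivity factor S, the constant for the left-handed substrate divided by that for the right-handed one at the flask's temperature, times the ratio of the substrates. In maple S was 6.67, and in birch it was 6.06. With equal substrates the share is S/(1+S), which gave 87.0% for maple and 85.8% for birch.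

I then went round again for birch, to see how far the substrate thinned. Precatalyst turned over in about 10.7 min, far shorter than the run, so I took the catalyst as fully formed. Balancing dissolution against decomposition, with decomposition at 8.05 × 10⁻⁵ /s, put the coupling partner at 13.0 mM. Adding the coupling loss of 2.92 × 10⁻⁵ /s lowered this to 10.2 mM. At that level, held over the whole run, I reckoned a fraction x = 2.22% of the left-handed substrate used. Using mean substrates, the ratio of the two rates, S times the ratio of the substrates, came to 6.01 and the birch share to 85.7%. Against maple's first-round value the gap was 1.3 percentage points, inside the margin of 1.5 points, so I counted the flasks as equal.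

The forecast said all alike, with 86.9% for maple (86.6% to 87%), 85.8% for birch (85.4% to 86%) and 86.3% for larch (86% to 86.6%), holding that “substrate depletion barely matters”. My birch figure was 85.7%, against its 85.8%.

The simulation gave all alike, with 86.9% in maple, 85.7% in birch and 86.3% in larch. In larch at 12.0 h the half-lives of left-handed and right-handed substrate by their coupling steps stood at 13 d and 85 d, both far longer than the 12 h run, and 98% of the left-handed substrate remained. Birch, with S at 6.06, kept 98% of it, against my 97.8%. In the neighbour flask like larch at 90 °C, S is 5.90, which gives 85.5%, and that flask read 85.4%.

(All constants are those of an exercise.)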